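**Remark:** the side chain is numbered from the benzylic carbon C1' to the terminal methyl C17'. Compounds 1, 2, 5, 6 and 16 are taken to be commercial, 5 in high enantiomeric purity.

## Analysis of the target

Hansfordiol G (21) is 5-[(8Z,15S)-15-hydroxyheptadec-8-en-1-yl]benzene-1,3-diol, a resorcinol ring whose C5 carries one unbranched seventeen-carbon chain. The chain holds two stereochemical elements: the Z-alkene C8'=C9' and the single stereocentre C15' (S), a secondary carbinol flanked by an ethyl group and the long chain. Five methylenes (C10'–C14') separate them, so neither can direct the other and each has to be set independently. The sensitive groups are the electron-rich resorcinol (easily oxidised and attacked by electrophiles), the isolated Z-alkene (no hydrogenation, no radical or acid isomerisation) and the carbinol, which must be masked in organometallic steps. The difficulty is a lack of handles rather than complexity: runs of seven and five methylenes lie between the three functional sites, so every C–C bond made inside them must leave no functionality behind. The C15' centre is also awkward for asymmetric catalysis because ethyl and n-alkyl are sterically alike, so it is best bought. The strategy rests on the C10'–C14' run: the bond C12'–C13' can be formed from two carboxylic acids by anodic double decarboxylation, which is traceless. C12' is the closest position to the alkene at which a primary radical leaves the Z geometry alone, and C13' lies two carbons from C15'.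

## Retrosynthetic reasoning

**21 from 20.** The two phenols and the carbinol are unmasked last. Two acetal-type phenol ethers and one silyl ether are chosen so that a single acid treatment removes all three without touching the alkene.

**20 from 15 and 19 (aryl–C1' bond).** The ring is cut from the chain at C1'. If the chain is carried as a C18 acid, the carboxyl carbon is a disposable activating group: redox-active ester 15 gives a primary radical at C1' that nickel joins to arylzinc 19. The gain is that the oxidisable arene enters after the electrolysis and the oxidative steps. Arylzinc 19 comes from bromide 17, the bis-protected form of commercial 16.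

**15 back to 11 (functional-group changes only).** Ester 15 comes from silyloxy acid 14, 14 from hydroxy acid 12, and 12 from diester 11 by cleavage of both esters. The acetate is the right group for the electrolysis but not for active-ester formation and the arylzinc coupling, so it is exchanged for a silyl ether once the chain is complete.

**11 from 4 and 10 (C12'–C13' bond, the key disconnection).** The cut is placed in the middle of the pentamethylene run. Both fragments then end in a CH2–CO2H group, and the forward reaction only has to pair two primary radicals. A cut one bond nearer the alkene would put the radical in a homoallylic position, where the geometry can scramble. A cut nearer C15' would place the radical next to the oxygen-bearing carbon. The step must deliver cross-coupling over self-coupling and keep the alkene, the acetate and the methyl ester intact.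

**4 from 1 and 2 (C8'=C9').** The alkene is cut into phosphonium salt 1 and aldehyde ester 2. The non-stabilised ylide sets the Z geometry. The two ends of 4 arrive already differentiated, a free acid for the electrolysis and a methyl ester for later.

**10 from 8, 7, 5 and 6.** The stereocentre is taken from epoxide 5, opened at its unsubstituted carbon by allyl reagent 6 to give 7. Acetylation gives 8, and oxidative cleavage of the terminal alkene reveals the carboxyl group of 10. The hydroxyl is acylated before the carboxyl exists, so a free 4-hydroxy acid, which would close to its lactone, is never formed.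

## Alternatives that were turned down

**Alternative 1: build the resorcinol ring by a polyketide-type aldol.** The ring is disconnected between the chain-bearing carbon and its neighbour, giving the open-chain 3,5,7-triketo ester A2. In the forward step a mild base forms the C2 carbanion of A2, which adds to the C7 ketone. Loss of water and enolisation then give resorcylate A1, and ester removal (saponification, decarboxylation) and desilylation finish the synthesis.
- For: it needs no transition metal, no phenol protection and no aryl organometallic. On these points it is stronger than the chosen route.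
- Against: A2 must be made by acylating a diketo-ester polyanion with an activated form of the same C18 acid that the chosen route makes as 14. The chain, which is the real problem, is therefore left unsolved. A2 can also close by competing Claisen-type or O-cyclisation modes, and the ester of A1 has to be removed afterwards.
- Comparison: from 14 about four operations are needed against three (steps 8, 11, 12) plus two short steps to 19. The chosen route offers a ring of unambiguous substitution pattern taken from the shelf.

**Alternative 2: enantioconvergent nickel coupling at C14'–C15'.** The chain is cut next to the stereocentre into the racemic α-chloro boronic ester A4 and the long alkylzinc iodide A5. A chiral diamine–nickel catalyst converts both enantiomers of A4, through a common α-boryl radical, into the (S)-boronic ester A3. Oxidation of the C–B bond with retention and acetal cleavage would follow.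
- For: the stereocentre is set by the catalyst, either enantiomer is reachable by changing the ligand, and no chiral-pool material is needed. In that flexibility it is stronger than the chosen route.
- Against: the enantiomeric purity is decided in the last C–C bond formation on the most advanced intermediate and cannot be upgraded, since every compound is an oil. A5 contains the arene, the Z-alkene and fourteen chain carbons, so the chain problem is only moved into a fragment synthesis of its own. An extra oxidation step is needed.
- Comparison: the chosen route buys C15' in 5 and never breaks a bond to it, and it needs fewer steps overall.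

**Alternative 3: Zweifel olefination at C9'–C10'.** The chain is cut at the alkene into the (E)-alkenylboronic ester A7 and the alkyllithium A8. A8 adds to boron to give an ate complex. Electrophilic iodination then triggers migration of C10' from boron to C9', and base-induced anti elimination gives the Z-alkene A6, which is the same compound as 20.
- For: the Z geometry follows stereospecifically from the mechanism. That is stronger than the kinetic selectivity of the Wittig reaction in step 1. The coupling is convergent and metal-free.
- Against: the electrophilic iodine meets a bis(alkoxy)benzene ring that is itself readily iodinated. A8 requires low-temperature halogen–lithium exchange. A7 and A8 are both multistep fragments, and A7 still needs an aryl–alkyl bond.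
- Comparison: the chosen route brings the arene in after all oxidising and electrophilic operations and uses short commercial building blocks. The price is an alkene geometry that depends on kinetic control.

Key step: step 5

## Route

**Step 1**
Reactants: 1 (4-carboxybutyl)triphenylphosphonium bromide; 2 methyl 9-oxononanoate
Product: 4 (Z)-14-methoxy-14-oxotetradec-5-enoic acid, via phosphorus ylide 3 (not isolated)
Conditions: NaN(SiMe3)2 (2.1 equiv), THF, 0 °C; then 2, −78 °C → rt; 1 M HCl work-up
Reagents that add atoms: none
Why: Wittig olefination with a non-stabilised ylide under lithium-free conditions; kinetic formation of the cis-oxaphosphetane should give the Z-alkene. The carboxyl group is protected as its sodium salt, the methyl ester is untouched at low temperature, and the acid product is separated from the phosphine oxide by base extraction.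

**Step 2**
Reactants: 5 (S)-1,2-epoxybutane; 6 allylmagnesium bromide
Product: 7 (S)-hept-6-en-3-ol
Conditions: CuI (10 mol %), THF/Et2O, −30 → 0 °C; 1 M HCl quench at 0 °C
Reagents that add atoms: none
Why: Copper-catalysed SN2 opening of a terminal epoxide by a Grignard reagent at the unsubstituted carbon. No bond to the stereocentre is broken, so the S configuration of 5 is carried over unchanged.

**Step 3**
Reactants: 7 (S)-hept-6-en-3-ol
Product: 8 (S)-hept-6-en-3-yl acetate
Conditions: Ac2O, pyridine, DMAP (cat.), CH2Cl2, 0 °C → rt
Reagents that add atoms: acetic anhydride, CC(=O)OC(C)=O
Why: DMAP-catalysed O-acylation of a secondary alcohol; the C–O bond at the stereocentre is not touched.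

**Step 4**
Reactants: 8 (S)-hept-6-en-3-yl acetate
Product: 10 (S)-4-acetoxyhexanoic acid, via aldehyde 9 (not isolated)
Conditions: RuCl3·xH2O (2 mol %), NaIO4 (4.1 equiv), MeCN/EtOAc/H2O, rt
Reagents that add atoms: sodium periodate, [Na+].[O-]I(=O)(=O)=O
Why: Oxidative cleavage of a terminal alkene by catalytic RuO4 generated in situ (Sharpless conditions), which passes through the aldehyde to the acid. The acetate is inert, and because the hydroxyl is already acylated no lactone can form.

**Step 5**
Reactants: 4 (Z)-14-methoxy-14-oxotetradec-5-enoic acid; 10 (S)-4-acetoxyhexanoic acid
Product: 11 methyl (9Z,16S)-16-acetoxyoctadec-9-enoate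
Conditions: 4 (1 equiv), 10 (4 equiv), NaOMe (5 mol % of total acid), MeOH, undivided cell, smooth Pt foil anode and cathode, constant current about 0.2 A cm−2, 40–45 °C, stopped near pH 7; AcOH quench
Reagents that add atoms: none
Why: Mixed Kolbe electrolysis; the closest known reaction type is the anodic cross-coupling of a Z-alkenoic acid with a second, saturated or acyloxy-substituted acid at platinum in partly neutralised methanol. Each carboxylate adsorbed on the anode gives up one electron and loses CO2, so 4 becomes a primary radical at C12' and 10 a primary radical at C13', and the two combine in the dense radical layer at the electrode to form the C12'–C13' bond. No ring is closed and no stereocentre is created; C15' sits two carbons from the radical carbon, none of its bonds takes part, and an acetate is a group known to pass the anode unchanged. Three selectivities are needed. Cross- over self-coupling cannot be steered by a reagent and is set by statistics: with 10 in fourfold excess most radicals from 4 should meet a radical from 10, and the small, volatile self-coupling product of 10 and unreacted 10 are easy to separate from 11. Radical over cation chemistry is secured by the substrates (both acids are unbranched at the α-carbon, so the second electron transfer is slow) and by the cell (smooth platinum, high current density, weakly acidic methanol). Retention of the Z-alkene is secured by the position of the cut: the radical from 4 is a pent-4-enyl radical, for which only the slow 4-exo and 5-endo closures exist, whereas a cut one bond closer would give a but-3-enyl radical that equilibrates with a cyclopropylmethyl radical and loses its geometry. The adsorbed carboxylate layer shields the isolated alkene and the esters from oxidation but would not shield an electron-rich arene, which is why the resorcinol is not yet present.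

**Step 6**
Reactants: 11 methyl (9Z,16S)-16-acetoxyoctadec-9-enoate
Product: 12 (9Z,16S)-16-hydroxyoctadec-9-enoic acid
Conditions: LiOH·H2O (5 equiv), THF/MeOH/H2O, 40 °C; then 1 M HCl to pH 3
Reagents that add atoms: lithium hydroxide, [Li+].[OH-]
Why: Saponification of the methyl ester and the acetate in one operation by acyl–oxygen cleavage, so the C15'–O bond and its configuration are retained. The hydroxyl is too remote from the carboxyl to lactonise.

**Step 7**
Reactants: 12 (9Z,16S)-16-hydroxyoctadec-9-enoic acid
Product: 14 (9Z,16S)-16-(tert-butyldimethylsilyloxy)octadec-9-enoic acid, via silyl ester 13 (not isolated)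
Conditions: TBSCl (2.5 equiv), imidazole (5 equiv), DMF, rt; then K2CO3, MeOH/THF/H2O, rt; 1 M HCl to pH 4 at 0 °C
Reagents that add atoms: tert-butyldimethylsilyl chloride, CC(C)(C)[Si](C)(C)Cl
Why: Silylation of both hydroxyl functions followed by selective solvolysis of the silyl ester, which is far more labile than the secondary silyl ether.

**Step 8**
Reactants: 14 (9Z,16S)-16-(tert-butyldimethylsilyloxy)octadec-9-enoic acid
Product: 15 1,3-dioxoisoindolin-2-yl (9Z,16S)-16-(tert-butyldimethylsilyloxy)octadec-9-enoate
Conditions: N-hydroxyphthalimide (1.1 equiv), N,N'-diisopropylcarbodiimide (1.1 equiv), DMAP (10 mol %), CH2Cl2, rt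
Reagents that add atoms: N-hydroxyphthalimide, O=C1N(O)C(=O)c2ccccc12
Why: Carbodiimide (Steglich-type) esterification gives the redox-active ester; the silyl ether and the alkene are inert.

**Step 9**
Reactants: 16 5-bromobenzene-1,3-diol
Product: 17 1-bromo-3,5-bis(methoxymethoxy)benzene
Conditions: MOMCl (2.6 equiv), iPr2NEt (3 equiv), CH2Cl2, 0 °C → rt
Reagents that add atoms: chloromethyl methyl ether, COCCl
Why: O-alkylation of both phenols to acetal ethers that tolerate organomagnesium and organozinc reagents and fall off in acid.

**Step 10**
Reactants: 17 1-bromo-3,5-bis(methoxymethoxy)benzene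
Product: 19 [3,5-bis(methoxymethoxy)phenyl]zinc chloride, via arylmagnesium bromide 18 (not isolated)
Conditions: Mg turnings (2.5 equiv), LiCl (1.25 equiv), THF, rt; then ZnCl2 (1.1 equiv, 1 M in THF), 0 °C → rt; titrated and used as the solution
Reagents that add atoms: zinc chloride, Cl[Zn]Cl
Why: LiCl-assisted magnesium insertion into the aryl bromide followed by transmetalation to zinc. The bromine is meta to both ethers, so no aryne pathway is open, and the acetal ethers are inert to the Grignard reagent.

**Step 11**
Reactants: 15 1,3-dioxoisoindolin-2-yl (9Z,16S)-16-(tert-butyldimethylsilyloxy)octadec-9-enoate; 19 [3,5-bis(methoxymethoxy)phenyl]zinc chloride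
Product: 20 tert-butyl{[(3S,9Z)-17-(3,5-bis(methoxymethoxy)phenyl)heptadec-9-en-3-yl]oxy}dimethylsilane
Conditions: NiCl2·glyme (20 mol %), 4,4'-di-tert-butyl-2,2'-bipyridine (40 mol %), 19 (3 equiv), THF/DMF, rt
Reagents that add atoms: none
Why: Nickel-catalysed decarboxylative Negishi-type arylation of a redox-active ester. A monovalent aryl nickel species reduces 15 by one electron, CO2 and phthalimide anion leave, and the primary radical at C1' is captured by nickel and coupled to the aryl group by reductive elimination from trivalent nickel. The radical is an oct-7-enyl radical with no favourable cyclisation, and the ethers are inert to the arylzinc.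

**Step 12**
Reactants: 20 tert-butyl{[(3S,9Z)-17-(3,5-bis(methoxymethoxy)phenyl)heptadec-9-en-3-yl]oxy}dimethylsilane
Product: 21 Hansfordiol G, 5-[(8Z,15S)-15-hydroxyheptadec-8-en-1-yl]benzene-1,3-diol
Conditions: conc. HCl (5 equiv) in MeOH, 45 °C
Reagents that add atoms: none
Why: Acid-catalysed acetal exchange with methanol removes both methoxymethyl groups and solvolyses the silyl ether in the same pot. No C–O bond at C15' is broken and the isolated Z-alkene is stable to dilute methanolic acid, so both stereochemical elements are retained.

## Compound list

1 | (4-carboxybutyl)triphenylphosphonium bromide | [Br-].OC(=O)CCCC[P+](c1ccccc1)(c1ccccc1)c1ccccc1 | starting material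
2 | methyl 9-oxononanoate | COC(=O)CCCCCCCC=O | starting material
3 | sodium 5-(triphenylphosphoranylidene)pentanoate | [Na+].[O-]C(=O)CCCC=P(c1ccccc1)(c1ccccc1)c1ccccc1 | intermediate
4 | (Z)-14-methoxy-14-oxotetradec-5-enoic acid | OC(=O)CCC/C=C\CCCCCCCC(=O)OC | intermediate
5 | (S)-1,2-epoxybutane | CC[C@H]1CO1 | starting material
6 | allylmagnesium bromide | C=CC[Mg]Br | starting material
7 | (S)-hept-6-en-3-ol | CC[C@H](O)CCC=C | intermediate
8 | (S)-hept-6-en-3-yl acetate | CC[C@H](OC(C)=O)CCC=C | intermediate
9 | (S)-6-oxohexan-3-yl acetate | CC[C@H](OC(C)=O)CCC=O | intermediate
10 | (S)-4-acetoxyhexanoic acid | CC[C@H](OC(C)=O)CCC(=O)O | intermediate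
11 | methyl (9Z,16S)-16-acetoxyoctadec-9-enoate | CC[C@H](OC(C)=O)CCCCC/C=C\CCCCCCCC(=O)OC | intermediate
12 | (9Z,16S)-16-hydroxyoctadec-9-enoic acid | CC[C@H](O)CCCCC/C=C\CCCCCCCC(=O)O | intermediate
13 | tert-butyldimethylsilyl (9Z,16S)-16-(tert-butyldimethylsilyloxy)octadec-9-enoate | CC[C@H](O[Si](C)(C)C(C)(C)C)CCCCC/C=C\CCCCCCCC(=O)O[Si](C)(C)C(C)(C)C | intermediate
14 | (9Z,16S)-16-(tert-butyldimethylsilyloxy)octadec-9-enoic acid | CC[C@H](O[Si](C)(C)C(C)(C)C)CCCCC/C=C\CCCCCCCC(=O)O | intermediate
15 | 1,3-dioxoisoindolin-2-yl (9Z,16S)-16-(tert-butyldimethylsilyloxy)octadec-9-enoate | CC[C@H](O[Si](C)(C)C(C)(C)C)CCCCC/C=C\CCCCCCCC(=O)ON1C(=O)c2ccccc2C1=O | intermediate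
16 | 5-bromobenzene-1,3-diol | Oc1cc(O)cc(Br)c1 | starting material
17 | 1-bromo-3,5-bis(methoxymethoxy)benzene | COCOc1cc(OCOC)cc(Br)c1 | intermediate
18 | [3,5-bis(methoxymethoxy)phenyl]magnesium bromide | COCOc1cc(OCOC)cc([Mg]Br)c1 | intermediate
19 | [3,5-bis(methoxymethoxy)phenyl]zinc chloride | COCOc1cc(OCOC)cc([Zn]Cl)c1 | intermediate
20 | tert-butyl{[(3S,9Z)-17-(3,5-bis(methoxymethoxy)phenyl)heptadec-9-en-3-yl]oxy}dimethylsilane | CC[C@H](O[Si](C)(C)C(C)(C)C)CCCCC/C=C\CCCCCCCc1cc(OCOC)cc(OCOC)c1 | intermediate
21 | Hansfordiol G, 5-[(8Z,15S)-15-hydroxyheptadec-8-en-1-yl]benzene-1,3-diol | CC[C@H](O)CCCCC/C=C\CCCCCCCc1cc(O)cc(O)c1 | target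

## Step count and least certain steps

Total step count: 12. Longest linear sequence: 9 steps (steps 2, 3, 4, 5, 6, 7, 8, 11, 12, from 5 to 21).

**Step 5 (key step).** The coupling is statistical, so self-coupling of each acid always accompanies the cross-coupling. If the radicals are oxidised further before they meet (Hofer–Moest pathway, favoured by a fouled anode, low current density or too much base), ether and alkene by-products take over. Late in the run the electrolyte turns basic and methanolysis of the acetate can begin.

The fallback replaces anodic radical pairing by a cathodic, nickel-mediated doubly decarboxylative coupling. It sets out from 4 and 10. Each acid is converted with N-hydroxyphthalimide and N,N'-diisopropylcarbodiimide into its redox-active ester: 1-(1,3-dioxoisoindolin-2-yl) 14-methyl (Z)-tetradec-5-enedioate F1 from 4, and 1,3-dioxoisoindolin-2-yl (S)-4-acetoxyhexanoate F2 from 10. F1 and an excess of F2 are then electrolysed with NiCl2·6H2O, 2,2':6',2''-terpyridine and AgNO3 in NMP, with a sacrificial Mg anode and a reticulated vitreous carbon cathode at rt. Both alkyl radicals are formed by reduction and joined on nickel, so no substrate is oxidised. The fallback comes back to the route at 11.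

**Step 11.** The primary radical may be reduced or abstract hydrogen before nickel captures it (net protodecarboxylation). The alkylnickel intermediate may undergo β-hydride elimination, or the arylzinc may attack the activated ester carbonyl directly. Incomplete metal insertion in step 10 would show up here as low conversion.

The fallback reverses the polarity of the coupling and sets out from 15. Decarboxylative borylation (bis(catecholato)diboron, DMAc, blue light; then pinacol, NEt3) gives tert-butyldimethyl{[(3S,9Z)-17-(4,4,5,5-tetramethyl-1,3,2-dioxaborolan-2-yl)heptadec-9-en-3-yl]oxy}silane F3. Suzuki–Miyaura coupling of F3 with 17 (Pd(OAc)2, 2-dicyclohexylphosphino-2',6'-diisopropoxybiphenyl, K3PO4, toluene/H2O, 90 °C) comes back to the route at 20.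

**Step 1.** Incomplete kinetic control in oxaphosphetane formation would erode the Z geometry. This erosion cannot be corrected later, because all downstream intermediates are oils that differ only in alkene geometry. Base-induced self-condensation of the aldehyde is a secondary risk.

The fallback sets the geometry by syn-hydrogenation of an alkyne and sets out from 2. Homologation with dimethyl (1-diazo-2-oxopropyl)phosphonate and K2CO3 in MeOH gives methyl dec-9-ynoate F4. Alkyl Sonogashira coupling of F4 with tert-butyl 4-bromobutanoate ([Pd(allyl)Cl]2, 1,3-bis(1-adamantyl)imidazolium chloride, CuI, Cs2CO3, DMF/Et2O, 45 °C) gives 1-tert-butyl 14-methyl tetradec-5-ynedioate F5. Semi-hydrogenation (H2, nickel boride prepared from Ni(OAc)2·4H2O and NaBH4, ethylenediamine, EtOH) gives 1-tert-butyl 14-methyl (Z)-tetradec-5-enedioate F6. Cleavage of the tert-butyl ester with CF3CO2H in CH2Cl2 comes back to the route at 4.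

## Further compounds

F1 | step 5 | 1-(1,3-dioxoisoindolin-2-yl) 14-methyl (Z)-tetradec-5-enedioate | COC(=O)CCCCCCC/C=C\CCCC(=O)ON1C(=O)c2ccccc2C1=O
F2 | step 5 | 1,3-dioxoisoindolin-2-yl (S)-4-acetoxyhexanoate | CC[C@H](OC(C)=O)CCC(=O)ON1C(=O)c2ccccc2C1=O
F3 | step 11 | tert-butyldimethyl{[(3S,9Z)-17-(4,4,5,5-tetramethyl-1,3,2-dioxaborolan-2-yl)heptadec-9-en-3-yl]oxy}silane | CC[C@H](O[Si](C)(C)C(C)(C)C)CCCCC/C=C\CCCCCCCB1OC(C)(C)C(C)(C)O1
F4 | step 1 | methyl dec-9-ynoate | COC(=O)CCCCCCCC#C
F5 | step 1 | 1-tert-butyl 14-methyl tetradec-5-ynedioate | COC(=O)CCCCCCCC#CCCCC(=O)OC(C)(C)C
F6 | step 1 | 1-tert-butyl 14-methyl (Z)-tetradec-5-enedioate | COC(=O)CCCCCCC/C=C\CCCC(=O)OC(C)(C)C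
A1 | alternative 1 | methyl 2,4-dihydroxy-6-[(8Z,15S)-15-(tert-butyldimethylsilyloxy)heptadec-8-enyl]benzoate | CC[C@H](O[Si](C)(C)C(C)(C)C)CCCCC/C=C\CCCCCCCc1cc(O)cc(O)c1C(=O)OC
A2 | alternative 1 | methyl (15Z,22S)-22-(tert-butyldimethylsilyloxy)-3,5,7-trioxotetracos-15-enoate | CC[C@H](O[Si](C)(C)C(C)(C)C)CCCCC/C=C\CCCCCCCC(=O)CC(=O)CC(=O)CC(=O)OC
A3 | alternative 2 | (S,Z)-2-[17-(3,5-bis(methoxymethoxy)phenyl)heptadec-9-en-3-yl]-4,4,5,5-tetramethyl-1,3,2-dioxaborolane | CC[C@H](B1OC(C)(C)C(C)(C)O1)CCCCC/C=C\CCCCCCCc1cc(OCOC)cc(OCOC)c1
A4 | alternative 2 | racemic 2-(1-chloropropyl)-4,4,5,5-tetramethyl-1,3,2-dioxaborolane | CCC(Cl)B1OC(C)(C)C(C)(C)O1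
A5 | alternative 2 | (Z)-[14-(3,5-bis(methoxymethoxy)phenyl)tetradec-6-en-1-yl]zinc iodide | I[Zn]CCCCC/C=C\CCCCCCCc1cc(OCOC)cc(OCOC)c1
A6 | alternative 3 | (S,Z)-tert-butyl{[17-(3,5-bis(methoxymethoxy)phenyl)heptadec-9-en-3-yl]oxy}dimethylsilane (identical with 20) | CC[C@H](O[Si](C)(C)C(C)(C)C)CCCCC/C=C\CCCCCCCc1cc(OCOC)cc(OCOC)c1
A7 | alternative 3 | (E)-2-[9-(3,5-bis(methoxymethoxy)phenyl)non-1-en-1-yl]-4,4,5,5-tetramethyl-1,3,2-dioxaborolane | CC1(C)OB(/C=C/CCCCCCCc2cc(OCOC)cc(OCOC)c2)OC1(C)C
A8 | alternative 3 | [(S)-6-(tert-butyldimethylsilyloxy)octyl]lithium | CC[C@H](O[Si](C)(C)C(C)(C)C)CCCCC[Li]
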